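All runs are simulated with constants of no real substance; the scatter is artificial.

Time is what I hold equal: the last rows of the dusk and noon runs both stand at 25.0 min, with the same J and X, and they differ in D.

in all of them: J 0.10 M; X 93 µM

| flask | D | remark | time |
|---|---|---|---|
| dusk | 0.048 M | run made earlier |  |
| noon | 0.071 M | run made earlier |  |
| flask | 0.0950 M |  | 40 min |

| run | time / min | Q / % | L / % |
|---|---|---|---|
| dusk | 5.00 | 1.6 | 0 |
| dusk | 10.0 | 3.4 | 0.1 |
| dusk | 15.0 | 5.1 | 0 |
| dusk | 20.0 | 7.3 | 0 |
| dusk | 25.0 | 11.3 | 0.1 |
| noon | 2.00 | 0 | 0 |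
| noon | 6.00 | 1.2 | 0 |
| noon | 12.0 | 5.3 | 0.2 |
| noon | 15.0 | 7.1 | 0.8 |
| noon | 25.0 | 13.0 | 0.8 |

(scatter of a reading: 0.5 percentage points)

- the Q and L together standing at 40 min, as a percentage of the J charged
- concentration of Q in solution at 40 min, in percent of saturation

I read the L column first. Its highest entry is 0.8% against a scatter of 0.5 percentage points, so I read no solid in either run, and I take y, the Q and L together, as the Q column. I therefore place saturation above the 13.0% of Q read in the noon run.

Now I read the last rows against each other. D rises from 0.048 M to 0.071 M, and Q from 11.3% to 13.0%. The logarithm of the ratio of Q over that of the ratio of D is n = 0.358, the apparent reaction order in D, read with the scatter. On this scale zero means D doesn't matter and one means Q follows D in proportion.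

Carrying the noon row to 0.0950 M with n gives 14.4% at 25.0 min. I assume y then grows in proportion to time, which the rows support only roughly, and reach 23.1% at 40 min. With saturation placed above the noon Q, my reckoning puts sat below about 178%.

The forecast says 30% (23% to 37%) and 250% (100% to 600%), calling the rate “roughly first order in D”, where my n is 0.358.

The flask gives y = 26.5% and sat = 50.0%, with L at 0%.

    J + X ⇌ X + E (K = 0.940, k = 4.80 M⁻¹ s⁻¹)
    X + E ⇌ G (K = 28.0 M⁻¹, k = 9.80 M⁻¹ s⁻¹)
    D + G → X + Q (k = 13.0 M⁻¹ s⁻¹)
    L ⇌ Q, rate k4*(cs4 - [Q]) while solid is left; crystals form when [Q] > cs4 (solubility = 0.0530 M, k = 0.00850 s⁻¹)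

The dusk run carried to 40 min, without scatter, stands at 19.9%; n turns that into 25.4% for this flask, which itself stands at 26.5%. The same flask read at 25 min gives 14.9%, where n gave 14.4%. At 40 min the flask is not at rest: 51% of the J and 72% of the D are left. At 400 min y stands at 91.8%, with J down to 4.45% of its charge and D to 3.34% of its own, and within that y, 38.8% of the J charged stands as L.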